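**Plan**

- Retrosynthesis: the C1–C10 oxirane and the two acetates are removed first. The butenolide is cut at C7=C11 and at the C6–O acyl bond. The carbocycle is cut at C8–C9, in the sense of a CO2-extruding ring contraction of a 12-membered allyl β-keto lactone. That lactone is cut at C7–C8, C2–C3 and C4=C5.
- Forward: an acyclic C9→C7 chain is built from three small pieces and closed to a 12-membered 1-oxacyclododecadiene-2,4-dione (temporary ring). Pd(0) then excises O–C(=O) as CO2, giving the ten-membered carbocycle. The butenolide is annulated on C6/C7, then acetates, then the oxirane.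
- Enabling feature: in the macrolactone the ring oxygen sits on C9, allylic to C10=C1, and the acyl side is a β-keto ester (C7=O, C8H2). Ionisation gives a tethered allyl/enolate pair that can rejoin only as C8–C9, because the E C4=C5 bond forbids the eight-membered alternative.
- Stereochemistry: C6 comes from (S)-glyceraldehyde acetonide; C3 from a catalyst-controlled vinylogous Mukaiyama aldol; both E alkenes from the stabilised Wittig and the aldol, carried through the key step. The (1R,10R)-oxirane comes from peripheral peracid attack on the germacradiene.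

Key step: step 12

Remark: germacrane numbering is used throughout (ring C1–C10; C11 lactone α-carbon, C12 lactone carbonyl, C13 CH2O on C11, C14 methyl on C10, C15 methyl on C4).
Remark: the aldol catalyst antipode is the one that delivers the dienolate to the Si face of the aldehyde; it is written as (S,S), and the (R,R) antipode is used if the facial sense proves opposite.

Step 1
Reactants: 1 (S)-2,2-dimethyl-1,3-dioxolane-4-carbaldehyde; 2 2-(triphenylphosphoranylidene)propanal
Product: 3 (2E)-3-[(4R)-2,2-dimethyl-1,3-dioxolan-4-yl]-2-methylprop-2-enal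
Conditions: PhMe, 80 °C
Reagents that add atoms: none
Why: Wittig olefination with a formyl-stabilised ylide, which is E-selective for the new trisubstituted C4=C5 bond and neutral enough to keep the α-alkoxy stereocentre of 1 (the future C6) intact.

Step 2
Reactants: 4 methyl tiglate
Product: 5 tert-butyl[(1-methoxy-2-methylbuta-1,3-dien-1-yl)oxy]dimethylsilane
Conditions: LDA (commercial solution), THF/DMPU, −78 °C; TBSCl
Reagents that add atoms: tert-butyldimethylsilyl chloride, CC(C)(C)[Si](C)(C)Cl
Why: Kinetic γ-deprotonation of the enoate and O-silylation (silyl dienol ether formation) give the vinylogous silyl ketene acetal that carries C9, C10, C14, C1 and C2.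

Step 3
Reactants: 3 enal; 5 silyl dienol ether
Product: 6 methyl (2E,5S,6E)-7-[(4R)-2,2-dimethyl-1,3-dioxolan-4-yl]-5-hydroxy-2,6-dimethylhepta-2,6-dienoate
Conditions: SiCl4 (1.1 equiv), (S,S)-binaphthyldiamine-derived bisphosphoramide (2 mol %), iPr2NEt (10 mol %), CH2Cl2, −78 °C; aq. NaHCO3/KF
Reagents that add atoms: none
Why: Catalytic enantioselective vinylogous Mukaiyama aldol addition (chiral Lewis base-activated SiCl4) joins C2 to C3 through the γ-carbon of the dienolate, the phosphoramide-bound silicon cation blocking the Re face of the conjugated aldehyde so that the C3 carbinol is set S by catalyst control, while the enoate double bond (C10=C1) re-forms in the conjugated E geometry.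

Step 4
Reactants: 6 hydroxy ester
Product: 7 methyl (2E,5S,6E)-5-[(tert-butyldimethylsilyl)oxy]-7-[(4R)-2,2-dimethyl-1,3-dioxolan-4-yl]-2,6-dimethylhepta-2,6-dienoate
Conditions: TBSCl, imidazole, DMF, rt
Reagents that add atoms: tert-butyldimethylsilyl chloride, CC(C)(C)[Si](C)(C)Cl
Why: Standard silylation of the secondary allylic alcohol gives a TBS ether that is inert to hydride, SmI2 and Pd(0) and cannot ionise as an allylic leaving group.

Step 5
Reactants: 7 silyl ether ester
Product: 8 (2E,5S,6E)-5-[(tert-butyldimethylsilyl)oxy]-7-[(4R)-2,2-dimethyl-1,3-dioxolan-4-yl]-2,6-dimethylhepta-2,6-dien-1-ol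
Conditions: DIBAL-H (2.5 equiv), CH2Cl2, −78 °C; Rochelle salt
Reagents that add atoms: none
Why: DIBAL-H reduction of the conjugated ester to the primary allylic alcohol (C9) proceeds at low temperature without touching the acetonide, the silyl ether or the alkenes.

Step 6
Reactants: 8 allylic alcohol
Product: 9 (2E,5S,6E)-5-[(tert-butyldimethylsilyl)oxy]-7-[(4R)-2,2-dimethyl-1,3-dioxolan-4-yl]-2,6-dimethylhepta-2,6-dien-1-yl bromoacetate
Conditions: BrCH2COBr, 2,6-lutidine, CH2Cl2, −78 to 0 °C
Reagents that add atoms: bromoacetyl bromide, BrCC(Br)=O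
Why: O-Acylation of the primary allylic alcohol with an acid bromide and a hindered base installs the allyl ester that is both the Reformatsky donor and, later, the leaving group of the key step.

Step 7
Reactants: 9 acetonide
Product: 10 (2E,5S,6E,8R)-5-[(tert-butyldimethylsilyl)oxy]-8,9-dihydroxy-2,6-dimethylnona-2,6-dien-1-yl bromoacetate
Conditions: AcOH/THF/H2O (4:1:1), 35 °C
Reagents that add atoms: none
Why: Acid-catalysed hydrolysis of the terminal isopropylidene acetal is much faster than cleavage of the secondary TBS ether or of the ester under these mild conditions.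

Step 8
Reactants: 10 diol
Product: 11 (2E,5S,6E,8R)-5-[(tert-butyldimethylsilyl)oxy]-2,6-dimethyl-8,9-bis[(triethylsilyl)oxy]nona-2,6-dien-1-yl bromoacetate
Conditions: TESOTf (2.4 equiv), 2,6-lutidine, CH2Cl2, −78 °C
Reagents that add atoms: triethylsilyl trifluoromethanesulfonate, CC[Si](CC)(CC)OS(=O)(=O)C(F)(F)F
Why: Silylation with a silyl triflate and a non-nucleophilic base protects both hydroxyls without attacking the bromoacetate.

Step 9
Reactants: 11 bis-TES ether
Product: 12 (2E,5S,6E,8R)-5-[(tert-butyldimethylsilyl)oxy]-2,6-dimethyl-9-oxo-8-[(triethylsilyl)oxy]nona-2,6-dien-1-yl bromoacetate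
Conditions: (COCl)2, DMSO, CH2Cl2, −78 to −40 °C; then Et3N
Reagents that add atoms: none
Why: Under Swern conditions a primary triethylsilyl ether is cleaved and oxidised directly to the aldehyde whereas secondary TES and TBS ethers are inert, so the configurationally labile α-silyloxy aldehyde is formed without a free α-hydroxy aldehyde stage.

Step 10
Reactants: 12 bromoacetate aldehyde
Product: 13 (5R,6E,8S,10E)-8-[(tert-butyldimethylsilyl)oxy]-4-hydroxy-7,11-dimethyl-5-[(triethylsilyl)oxy]-1-oxacyclododeca-6,10-dien-2-one (12-membered lactone, both C4 epimers)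
Conditions: SmI2 (2.5 equiv), THF (0.005 M, slow addition), −78 to 0 °C
Reagents that add atoms: none
Why: Samarium(II)-mediated intramolecular Reformatsky reaction, in which the C–Br bond is reduced far faster than the aldehyde and the samarium enolate adds to the aldehyde under high dilution to close the 12-membered lactone at C7–C8 (the new carbinol centre is a mixture and is erased in the next step).

Step 11
Reactants: 13 β-hydroxy macrolactone
Product: 14 (5R,6E,8S,10E)-8-[(tert-butyldimethylsilyl)oxy]-7,11-dimethyl-5-[(triethylsilyl)oxy]-1-oxacyclododeca-6,10-diene-2,4-dione (12-membered allyl β-keto lactone)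
Conditions: Dess–Martin periodinane, NaHCO3, CH2Cl2, 0 °C to rt
Reagents that add atoms: none
Why: Dess–Martin oxidation of the β-hydroxy lactone under buffered, non-epimerising conditions gives the allyl β-keto lactone required for the key step.

Step 12
Reactants: 14 allyl β-keto macrolactone
Product: 15 (2R,3E,5S,7E)-5-[(tert-butyldimethylsilyl)oxy]-4,8-dimethyl-2-[(triethylsilyl)oxy]cyclodeca-3,7-dien-1-one
Conditions: Pd(PPh3)4 (10 mol %), PhMe (0.003 M), 40 °C
Reagents that add atoms: none
Why: Proposed new method: Pd(0) ionises the allylic C9–O bond of the macrolactone to a tethered η3-allylpalladium β-keto carboxylate, which loses CO2 to give the C8 enolate; C–C bond formation between C8 and the CH2 terminus C9 then gives the cyclodecadienone, so the O–C(=O) unit is excised and the ring contracts from 12 to 10 atoms. The closest known reaction type is the Tsuji–Saegusa decarboxylative allylation of acyclic allyl β-keto esters (with the palladium-mediated decarboxylative ring contractions of small vinyl-substituted heterocycles and 1,3 O-to-C shifts of cyclic allyl enol ethers as ring-size-changing relatives), which has not been shown for a macrocyclic allyl β-keto lactone. The ten-membered ring closes by attack of the enolate carbon on the unsubstituted terminus of the allyl unit within the ion pair, the C10=C1 double bond ending up endocyclic (an intramolecular allylic alkylation, not an SN2′ process). No new stereocentre is formed: the step is stereoablative at C8 (keto and enol forms of 14 converge), C3 and C6 are spectators, and the E geometry of C1=C10 is carried over because collapse of the tight ion pair at C9 is expected to outrun η3–η1–η3 isomerisation at the substituted terminus C1. The step needs C- over O-allylation, attack at C9 and not C1, and an enolate that stays at C8: attack at C1 would require an (E)-cyclooctene and is excluded by the E C4=C5 bond, the enolate is generated regiospecifically by loss of CO2 and never towards C6, and the non-polar solvent and high dilution keep the ion pair tight and intramolecular.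

Step 13
Reactants: 15 silyl-protected cyclodecadienone
Product: 16 (2R,3E,5S,7E)-5-[(tert-butyldimethylsilyl)oxy]-2-hydroxy-4,8-dimethylcyclodeca-3,7-dien-1-one
Conditions: HF·pyridine, pyridine, THF, 0 °C
Reagents that add atoms: none
Why: Selective desilylation with buffered HF·pyridine cleaves the triethylsilyl ether over the more robust TBS ether and unmasks the C6 hydroxyl next to the C7 ketone.

Step 14
Reactants: 17 benzyl (diethoxyphosphoryl)acetate
Product: 18 benzyl 2-(diethoxyphosphoryl)-3-hydroxypropanoate (racemic)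
Conditions: (CH2O)n (1.05 equiv), piperidine (10 mol %), THF/H2O, 50 °C
Reagents that add atoms: paraformaldehyde (as formaldehyde), C=O
Why: Amine-catalysed aldol-type hydroxymethylation of the doubly activated methylene with formaldehyde, in which the adduct is protonated faster than it undergoes Horner–Wadsworth–Emmons elimination under these weakly basic conditions.

Step 15
Reactants: 18 hydroxy phosphonate
Product: 19 benzyl 3-[(tert-butyldimethylsilyl)oxy]-2-(diethoxyphosphoryl)propanoate (racemic)
Conditions: TBSCl, imidazole, CH2Cl2, 0 °C to rt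
Reagents that add atoms: tert-butyldimethylsilyl chloride, CC(C)(C)[Si](C)(C)Cl
Why: Standard silylation of the primary alcohol protects the future C13 oxygen as an ether that is a poor leaving group in the later olefination.

Step 16
Reactants: 19 benzyl ester
Product: 20 3-[(tert-butyldimethylsilyl)oxy]-2-(diethoxyphosphoryl)propanoic acid (racemic)
Conditions: H2 (1 atm), 10% Pd/C, EtOAc, rt
Reagents that add atoms: none
Why: Hydrogenolysis of the benzyl ester frees the carboxylic acid under neutral conditions, so the β-silyloxy phosphonate is never exposed to base.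

Step 17
Reactants: 16 α-ketol; 20 phosphono acid
Product: 22 (3S,6R,1(10)E,4E)-3,13-bis[(tert-butyldimethylsilyl)oxy]germacra-1(10),4,7(11)-trien-12,6-olide, via phosphonoacetate ester 21 (not isolated)
Conditions: DCC, DMAP (cat.), CH2Cl2, 0 °C; then LiCl, iPr2NEt, MeCN, 0 °C to rt
Reagents that add atoms: none
Why: Steglich esterification of the α-ketol followed in the same flask by an intramolecular Horner–Wadsworth–Emmons reaction (Masamune–Roush conditions) on the C7 ketone closes the butenolide, the five-membered ring fixing the C7=C11 geometry and the mild base sparing the C6–H.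

Step 18
Reactants: 22 bis-silyl butenolide
Product: 23 (3S,6R,1(10)E,4E)-3,13-dihydroxygermacra-1(10),4,7(11)-trien-12,6-olide
Conditions: HF·pyridine, THF/pyridine, 0 °C to rt
Reagents that add atoms: none
Why: Fluoride-mediated desilylation with buffered HF·pyridine removes both TBS ethers without base, so neither the C6 γ-proton of the butenolide nor the acid-sensitive 1,5-diene is put at risk.

Step 19
Reactants: 23 diol
Product: 24 (3S,6R,1(10)E,4E)-3,13-diacetoxygermacra-1(10),4,7(11)-trien-12,6-olide
Conditions: Ac2O, pyridine, DMAP (cat.), CH2Cl2, 0 °C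
Reagents that add atoms: acetic anhydride, CC(=O)OC(C)=O
Why: DMAP-catalysed acetylation esterifies the secondary allylic (C3) and primary allylic (C13) alcohols without affecting any stereocentre.

Step 20
Reactants: 24 diacetate
Product: 25 (1R,3S,6R,10R,4E)-3,13-diacetoxy-1,10-epoxygermacra-4,7(11)-dien-12,6-olide (CNP0294733.1)
Conditions: mCPBA (1.05 equiv), NaHCO3, CH2Cl2, −20 to 0 °C
Reagents that add atoms: meta-chloroperoxybenzoic acid, OOC(=O)c1cccc(Cl)c1
Why: Prilezhaev epoxidation, in which only C1=C10 is electron-rich (C4=C5 carries two allylic acyloxy groups, C7=C11 is conjugated), the E alkene gives the trans-oxirane stereospecifically, and peracid attack on the exposed outer face of the crossed germacradiene conformer (C14 and C15 both on the β-face, as fixed by the 6α-lactone) should give the 1β,10α, i.e. (1R,10R), epoxide.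

**Compound list**

1 | (S)-2,2-dimethyl-1,3-dioxolane-4-carbaldehyde ((S)-glyceraldehyde acetonide) | O=C[C@@H]1COC(C)(C)O1 | starting material
2 | 2-(triphenylphosphoranylidene)propanal | CC(C=O)=P(c1ccccc1)(c1ccccc1)c1ccccc1 | starting material
3 | (2E)-3-[(4R)-2,2-dimethyl-1,3-dioxolan-4-yl]-2-methylprop-2-enal | O=C/C(C)=C/[C@@H]1COC(C)(C)O1 | intermediate
4 | methyl tiglate (methyl (2E)-2-methylbut-2-enoate) | C/C=C(\C)C(=O)OC | starting material
5 | tert-butyl[(1-methoxy-2-methylbuta-1,3-dien-1-yl)oxy]dimethylsilane (ketene acetal geometry not defined) | C=CC(C)=C(OC)O[Si](C)(C)C(C)(C)C | intermediate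
6 | methyl (2E,5S,6E)-7-[(4R)-2,2-dimethyl-1,3-dioxolan-4-yl]-5-hydroxy-2,6-dimethylhepta-2,6-dienoate | COC(=O)/C(C)=C/C[C@H](O)/C(C)=C/[C@@H]1COC(C)(C)O1 | intermediate
7 | methyl (2E,5S,6E)-5-[(tert-butyldimethylsilyl)oxy]-7-[(4R)-2,2-dimethyl-1,3-dioxolan-4-yl]-2,6-dimethylhepta-2,6-dienoate | COC(=O)/C(C)=C/C[C@H](O[Si](C)(C)C(C)(C)C)/C(C)=C/[C@@H]1COC(C)(C)O1 | intermediate
8 | (2E,5S,6E)-5-[(tert-butyldimethylsilyl)oxy]-7-[(4R)-2,2-dimethyl-1,3-dioxolan-4-yl]-2,6-dimethylhepta-2,6-dien-1-ol | OC/C(C)=C/C[C@H](O[Si](C)(C)C(C)(C)C)/C(C)=C/[C@@H]1COC(C)(C)O1 | intermediate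
9 | bromoacetate of 8 | BrCC(=O)OC/C(C)=C/C[C@H](O[Si](C)(C)C(C)(C)C)/C(C)=C/[C@@H]1COC(C)(C)O1 | intermediate
10 | (2E,5S,6E,8R)-5-[(tert-butyldimethylsilyl)oxy]-8,9-dihydroxy-2,6-dimethylnona-2,6-dien-1-yl bromoacetate | BrCC(=O)OC/C(C)=C/C[C@H](O[Si](C)(C)C(C)(C)C)/C(C)=C/[C@@H](O)CO | intermediate
11 | (2E,5S,6E,8R)-5-[(tert-butyldimethylsilyl)oxy]-2,6-dimethyl-8,9-bis[(triethylsilyl)oxy]nona-2,6-dien-1-yl bromoacetate | BrCC(=O)OC/C(C)=C/C[C@H](O[Si](C)(C)C(C)(C)C)/C(C)=C/[C@@H](O[Si](CC)(CC)CC)CO[Si](CC)(CC)CC | intermediate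
12 | (2E,5S,6E,8R)-5-[(tert-butyldimethylsilyl)oxy]-2,6-dimethyl-9-oxo-8-[(triethylsilyl)oxy]nona-2,6-dien-1-yl bromoacetate | BrCC(=O)OC/C(C)=C/C[C@H](O[Si](C)(C)C(C)(C)C)/C(C)=C/[C@@H](O[Si](CC)(CC)CC)C=O | intermediate
13 | (5R,6E,8S,10E)-8-[(tert-butyldimethylsilyl)oxy]-4-hydroxy-7,11-dimethyl-5-[(triethylsilyl)oxy]-1-oxacyclododeca-6,10-dien-2-one (C4 epimers) | OC1CC(=O)OC/C(C)=C/C[C@H](O[Si](C)(C)C(C)(C)C)/C(C)=C/[C@H]1O[Si](CC)(CC)CC | intermediate
14 | (5R,6E,8S,10E)-8-[(tert-butyldimethylsilyl)oxy]-7,11-dimethyl-5-[(triethylsilyl)oxy]-1-oxacyclododeca-6,10-diene-2,4-dione | O=C1CC(=O)OC/C(C)=C/C[C@H](O[Si](C)(C)C(C)(C)C)/C(C)=C/[C@H]1O[Si](CC)(CC)CC | intermediate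
15 | (2R,3E,5S,7E)-5-[(tert-butyldimethylsilyl)oxy]-4,8-dimethyl-2-[(triethylsilyl)oxy]cyclodeca-3,7-dien-1-one | O=C1CC/C(C)=C/C[C@H](O[Si](C)(C)C(C)(C)C)/C(C)=C/[C@H]1O[Si](CC)(CC)CC | intermediate
16 | (2R,3E,5S,7E)-5-[(tert-butyldimethylsilyl)oxy]-2-hydroxy-4,8-dimethylcyclodeca-3,7-dien-1-one | O=C1CC/C(C)=C/C[C@H](O[Si](C)(C)C(C)(C)C)/C(C)=C/[C@H]1O | intermediate
17 | benzyl (diethoxyphosphoryl)acetate | CCOP(=O)(OCC)CC(=O)OCc1ccccc1 | starting material
18 | benzyl 2-(diethoxyphosphoryl)-3-hydroxypropanoate (racemic) | CCOP(=O)(OCC)C(CO)C(=O)OCc1ccccc1 | intermediate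
19 | benzyl 3-[(tert-butyldimethylsilyl)oxy]-2-(diethoxyphosphoryl)propanoate (racemic) | CCOP(=O)(OCC)C(CO[Si](C)(C)C(C)(C)C)C(=O)OCc1ccccc1 | intermediate
20 | 3-[(tert-butyldimethylsilyl)oxy]-2-(diethoxyphosphoryl)propanoic acid (racemic) | CCOP(=O)(OCC)C(CO[Si](C)(C)C(C)(C)C)C(=O)O | intermediate
21 | (1R,2E,4S,6E)-4-[(tert-butyldimethylsilyl)oxy]-3,7-dimethyl-10-oxocyclodeca-2,6-dien-1-yl 3-[(tert-butyldimethylsilyl)oxy]-2-(diethoxyphosphoryl)propanoate (epimers at the phosphonate carbon; not isolated) | O=C1CC/C(C)=C/C[C@H](O[Si](C)(C)C(C)(C)C)/C(C)=C/[C@H]1OC(=O)C(CO[Si](C)(C)C(C)(C)C)P(=O)(OCC)OCC | intermediate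
22 | (3S,6R,1(10)E,4E)-3,13-bis[(tert-butyldimethylsilyl)oxy]germacra-1(10),4,7(11)-trien-12,6-olide | CC(C)(C)[Si](C)(C)OCC1=C2CC/C(C)=C/C[C@H](O[Si](C)(C)C(C)(C)C)/C(C)=C/[C@H]2OC1=O | intermediate
23 | (3S,6R,1(10)E,4E)-3,13-dihydroxygermacra-1(10),4,7(11)-trien-12,6-olide | OCC1=C2CC/C(C)=C/C[C@H](O)/C(C)=C/[C@H]2OC1=O | intermediate
24 | (3S,6R,1(10)E,4E)-3,13-diacetoxygermacra-1(10),4,7(11)-trien-12,6-olide | CC(=O)OCC1=C2CC/C(C)=C/C[C@H](OC(C)=O)/C(C)=C/[C@H]2OC1=O | intermediate
25 | (1R,3S,6R,10R,4E)-3,13-diacetoxy-1,10-epoxygermacra-4,7(11)-dien-12,6-olide (CNP0294733.1) | CC(=O)OCC1=C2CC[C@@]3(C)O[C@@H]3C[C@H](OC(C)=O)/C(C)=C/[C@H]2OC1=O | target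

**Totals**

Total step count: 20. Longest linear sequence: 16 steps (steps 1, 3–13, 17–20).

**Steps most likely to fail**

1. Step 12 (Proposed new method). The ion pair may not collapse cleanly. Possible processes are loss of the C1=C10 geometry by η3–η1–η3 isomerisation, proton transfer within the pair (quenched enolate plus a diene), or intermolecular recombination to oligomers. The fallback uses known chemistry, sets out from 14 and returns at 15. Heating 14 with methanol and catalytic DMAP in toluene (100 °C, acylketene-type transesterification of the β-keto ester) opens the lactone to methyl (4R,5E,7S,9E)-7-[(tert-butyldimethylsilyl)oxy]-11-hydroxy-6,10-dimethyl-3-oxo-4-[(triethylsilyl)oxy]undeca-5,9-dienoate F1. Methyl chloroformate and pyridine convert its C9 alcohol into the allylic methyl carbonate F2. A palladium-catalysed intramolecular allylic alkylation with the stabilised β-keto ester enolate (Tsuji–Trost macrocyclisation; Pd2(dba)3, dppe, THF, high dilution, 50 °C) closes the ten-membered ring directly, giving methyl (1RS,3R,4E,6S,8E)-6-[(tert-butyldimethylsilyl)oxy]-5,9-dimethyl-2-oxo-3-[(triethylsilyl)oxy]cyclodeca-4,8-diene-1-carboxylate F3. Ester cleavage with Me3SnOH (1,2-dichloroethane, 70 °C) and spontaneous decarboxylation of the β-keto acid give 15.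

2. Step 17. The phosphonate carbanion may expel silanolate (E1cB), or the base may enolise C6, causing epimerisation or migration of C4=C5 into conjugation, before or after ring closure. The fallback sets out from 16 and returns at 23. Esterification of 16 with bromo(diethoxyphosphoryl)acetic acid (DCC, CH2Cl2, 0 °C) gives (1R,2E,4S,6E)-4-[(tert-butyldimethylsilyl)oxy]-3,7-dimethyl-10-oxocyclodeca-2,6-dien-1-yl bromo(diethoxyphosphoryl)acetate F4. This phosphonate is more acidic and has no β-leaving group, so it closes with LiCl/Et3N at 0 °C by intramolecular Horner–Wadsworth–Emmons reaction to (3S,6R,1(10)E,4E)-11-bromo-3-[(tert-butyldimethylsilyl)oxy]-13-norgermacra-1(10),4,7(11)-trien-12,6-olide F5. Stille coupling with (tributylstannyl)methanol (Pd2(dba)3, AsPh3, CuI, NMP, 40 °C) installs C13 as (3S,6R,1(10)E,4E)-3-[(tert-butyldimethylsilyl)oxy]-13-hydroxygermacra-1(10),4,7(11)-trien-12,6-olide F6. HF·pyridine then gives 23.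

3. Step 20. Facial selectivity may be poor if the conformer with C14 on the α-face is populated, giving the 1α,10β-oxirane, and the acid by-product may trigger transannular opening of the epoxide. The fallback sets out from 24 and returns at 25. Substrate control is replaced by reagent control: a Shi asymmetric epoxidation of the E-trisubstituted C1=C10 bond, using the fructose-derived ketone antipode matched to the 1β,10α face (Oxone, buffered MeCN/dimethoxymethane–H2O, 0 °C). This fallback makes no new compound (F0).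

**Further compounds**

F1 | step 12 | methyl (4R,5E,7S,9E)-7-[(tert-butyldimethylsilyl)oxy]-11-hydroxy-6,10-dimethyl-3-oxo-4-[(triethylsilyl)oxy]undeca-5,9-dienoate | OC/C(C)=C/C[C@H](O[Si](C)(C)C(C)(C)C)/C(C)=C/[C@@H](O[Si](CC)(CC)CC)C(=O)CC(=O)OC
F2 | step 12 | methyl (4R,5E,7S,9E)-7-[(tert-butyldimethylsilyl)oxy]-11-[(methoxycarbonyl)oxy]-6,10-dimethyl-3-oxo-4-[(triethylsilyl)oxy]undeca-5,9-dienoate | COC(=O)OC/C(C)=C/C[C@H](O[Si](C)(C)C(C)(C)C)/C(C)=C/[C@@H](O[Si](CC)(CC)CC)C(=O)CC(=O)OC
F3 | step 12 | methyl (1RS,3R,4E,6S,8E)-6-[(tert-butyldimethylsilyl)oxy]-5,9-dimethyl-2-oxo-3-[(triethylsilyl)oxy]cyclodeca-4,8-diene-1-carboxylate | O=C1C(C(=O)OC)C/C(C)=C/C[C@H](O[Si](C)(C)C(C)(C)C)/C(C)=C/[C@H]1O[Si](CC)(CC)CC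
F4 | step 17 | (1R,2E,4S,6E)-4-[(tert-butyldimethylsilyl)oxy]-3,7-dimethyl-10-oxocyclodeca-2,6-dien-1-yl bromo(diethoxyphosphoryl)acetate | O=C1CC/C(C)=C/C[C@H](O[Si](C)(C)C(C)(C)C)/C(C)=C/[C@H]1OC(=O)C(Br)P(=O)(OCC)OCC
F5 | step 17 | (3S,6R,1(10)E,4E)-11-bromo-3-[(tert-butyldimethylsilyl)oxy]-13-norgermacra-1(10),4,7(11)-trien-12,6-olide | BrC1=C2CC/C(C)=C/C[C@H](O[Si](C)(C)C(C)(C)C)/C(C)=C/[C@H]2OC1=O
F6 | step 17 | (3S,6R,1(10)E,4E)-3-[(tert-butyldimethylsilyl)oxy]-13-hydroxygermacra-1(10),4,7(11)-trien-12,6-olide | OCC1=C2CC/C(C)=C/C[C@H](O[Si](C)(C)C(C)(C)C)/C(C)=C/[C@H]2OC1=O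
F0 | step 20 | none | none
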